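**Retrosynthetic overview**
1. Target 36 comes from desilylation and C4'-acylation of spiro-trione 32 with (S)-2-methylbutanoic acid. The trione ring is closed last, by Dieckmann condensation of acetyl/ester 31.
2. The key bond is C1'–C2', made by an intermolecular Evans aldol of hydrindane aldehyde 20 with propionimide 21. The temporary C1' carbinol then steers a Fráter–Seebach prenylation that sets quaternary C2'.
3. Spiro C6 is fixed by lactonisation of a 6,6-diester through the 1α-alkoxide, which can reach only the α ester. The lactone bridge also forces MeMgBr onto the β face of the C4 ketone.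
4. The cis-hydrindane comes from cyclopentenone by asymmetric 1,4-addition of isopropenyl, Mannich methylenation, Michael addition of dibenzyl malonate and intramolecular allylation.
5. Ring order: cyclopentane (bought) → cyclohexane ring → temporary lactone bridge → cyclohexanetrione ring.

**Locants and faces:** hydrindane C1–C7a, with C1 the five-ring carbinol, C4 the six-ring carbinol and C6 the spiro carbon. Trione ring: C1' (C=O next to the quaternary carbon), C2' (Me, prenyl), C3', C4' (acyl-bearing), C5'. β is the face carrying H-3a and H-7a. "Cage" means the cis-hydrindane whose 6α-carbonyl (C5') is tied to 1α-O as a δ-lactone.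

**Assumption:** hydroxy lactone 16 is taken to stay the six-membered O-1 lactone. An O-4 lactone isomer would carry its silyl group on O-1 and converge again at 31.

Step 1
Reactants: 1 cyclopent-2-en-1-one; 2 isopropenylmagnesium bromide
Product: 4 (S)-trimethyl{[3-(prop-1-en-2-yl)cyclopent-1-en-1-yl]oxy}silane, via isopropenylzinc chloride 3 (not isolated)
Conditions: 2, ZnCl2, THF, 0 °C; then 1, Me3SiCl, [RhCl((S)-binap)]2 (1.5 mol%), THF, 20 °C; cold aq NaHCO3
Reagents that add atoms: chlorotrimethylsilane C[Si](C)(C)Cl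
Why: In this rhodium/BINAP-catalysed asymmetric 1,4-addition under aprotic organozinc/Me3SiCl conditions, the (S)-binap alkenylrhodium species adds to one enone face and sets C3a as S, while the chlorosilane traps the enolate regiospecifically on the C7a side.

Step 2
Reactants: 4 silyl enol ether
Product: 5 (2S,3S)-2-[(dimethylamino)methyl]-3-(prop-1-en-2-yl)cyclopentan-1-one (trans)
Conditions: [Me2N=CH2]I, CH2Cl2, rt; aq NaHCO3
Reagents that add atoms: N,N-dimethylmethyleneiminium iodide (Eschenmoser's salt) C[N+](C)=C.[I-]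
Why: The Mannich reaction of a regiodefined silyl enol ether with a preformed iminium salt places C7 on C7a only and anti to the isopropenyl group, and this centre stays epimerisable until step 5.

Step 3
Reactants: 5 Mannich base; 6 dibenzyl malonate
Product: 9 dibenzyl 2-{[(1R,5S)-2-oxo-5-(prop-1-en-2-yl)cyclopentyl]methyl}malonate (trans), via Mannich methiodide 7 (not isolated), via exo-methylene ketone 8 (not isolated)
Conditions: MeI, Et2O, rt; evaporate; 6 (1.5 equiv), K2CO3, MeCN, 0 °C → rt
Reagents that add atoms: none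
Why: Quaternisation and E1cB loss of trimethylamine release the α-methylene ketone slowly, and intermolecular Michael addition of the malonate captures it before it can dimerise or isomerise, giving the more stable trans ketone with C3a untouched.

Step 4
Reactants: 9 Michael adduct
Product: 10 dibenzyl 2-{[(1R,2S)-2-(3-chloroprop-1-en-2-yl)-5-oxocyclopentyl]methyl}malonate
Conditions: NCS, PhSeCl (5 mol%), CH2Cl2, rt
Reagents that add atoms: N-chlorosuccinimide O=C1CCC(=O)N1Cl
Why: Selenium-catalysed ene-type allylic chlorination attacks only the electron-rich 1,1-disubstituted alkene with allylic shift, leaves the malonate C–H and the ketone alone in the absence of base, and touches no stereocentre.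

Step 5
Reactants: 10 allylic chloride
Product: 12 dibenzyl (3aS,7aS)-4-methylidene-1-oxooctahydro-6H-indene-6,6-dicarboxylate (cis-fused), via trans-fused ketone 11 (not isolated)
Conditions: NaH, NaI (10 mol%), THF/DMF, 0 °C → rt; then DBU (0.3 equiv), rt; chromatography, minor trans isomer re-equilibrated
Reagents that add atoms: none
Why: Intramolecular malonate alkylation (6-exo SN2 on the allylic chloride) closes the cyclohexane ring, and enolate equilibration at C7a turns the first-formed trans ketone into the thermodynamically preferred cis-hydrindan-1-one, which sets C7a (S) relative to C3a.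

Step 6
Reactants: 12 cis-hydrindanone
Product: 13 dibenzyl (1R,3aS,7aS)-1-hydroxy-1-methyl-4-methylideneoctahydro-6H-indene-6,6-dicarboxylate (1β-Me, 1α-OH)
Conditions: MeMgBr, LaCl3·2LiCl, THF, −78 → −20 °C
Reagents that add atoms: methylmagnesium bromide C[Mg]Br
Why: The lanthanide-promoted Grignard 1,2-addition suppresses enolisation and ester attack, and the nucleophile comes from the convex β face of the cis-hydrindanone (anti to C7), giving C1 as R.

Step 7
Reactants: 13 hydroxy diester
Product: 14 cage lactone with 6β-CO2Bn, 1β-methyl and 4-methylidene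
Conditions: NaH (0.2 equiv), THF, 0 °C → rt
Reagents that add atoms: none
Why: In this alkoxide-catalysed lactonisation the 1α-alkoxide can reach only the 6α ester through a 1,3-diaxial bridge, so the two diastereotopic esters are told apart and the C6 configuration is fixed by geometry, while material from any trans-fused impurity cannot cyclise and is removed.

Step 8
Reactants: 14 cage lactone
Product: 15 4-oxo cage lactone (6β-CO2Bn)
Conditions: O3, CH2Cl2, −78 °C; then Me2S, −78 °C → rt
Reagents that add atoms: ozone [O-][O+]=O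
Why: Ozonolysis with reductive work-up cleaves the only alkene to the C4 ketone under neutral conditions, and C3a cannot epimerise because the lactone bridge tolerates only the cis ring fusion.

Step 9
Reactants: 15 keto lactone
Product: 16 4α-hydroxy-4β-methyl cage lactone (6β-CO2Bn)
Conditions: MeMgBr, LaCl3·2LiCl, THF, −78 °C; AcOH quench at −78 °C
Reagents that add atoms: methylmagnesium bromide C[Mg]Br
Why: In this chemoselective Grignard 1,2-addition the ketone reacts ahead of the neopentyl ester and lactone, the lactone bridge covers the α face, and methyl therefore enters from the open β face (equatorial attack) to set C4 as R with 4α-OH.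

Step 10
Reactants: 16 tertiary alcohol
Product: 17 4α-triethylsilyloxy-4β-methyl cage lactone (6β-CO2Bn)
Conditions: Et3SiOTf, 2,6-lutidine, CH2Cl2, 0 °C → rt
Reagents that add atoms: triethylsilyl trifluoromethanesulfonate CC[Si](CC)(CC)OS(=O)(=O)C(F)(F)F
Why: Silyl triflate silylation caps the axial tertiary alcohol, with the silyl group pointing outward, so that no acidic or nucleophilic oxygen sits next to the lactone in the later base steps.

Step 11
Reactants: 17 benzyl ester
Product: 18 cage lactone 6β-carboxylic acid (4α-OTES)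
Conditions: H2 (1 atm), Pd/C, EtOAc, rt
Reagents that add atoms: none
Why: Hydrogenolysis removes the benzyl group under neutral conditions without touching lactone or silyl ether, and the malonic-type half acid is kept at or below room temperature to avoid decarboxylation.

Step 12
Reactants: 18 acid
Product: 19 6β-hydroxymethyl cage lactone (4α-OTES)
Conditions: BH3·SMe2, THF, 0 °C → rt; aq MeOH
Reagents that add atoms: none
Why: Borane reduces the free carboxylic acid through an acyloxyborane much faster than the hindered lactone.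

Step 13
Reactants: 19 primary alcohol
Product: 20 6β-carbaldehyde cage lactone (4α-OTES)
Conditions: Dess–Martin periodinane, pyridine, CH2Cl2, 0 °C → rt
Reagents that add atoms: none
Why: Buffered Dess–Martin oxidation gives the non-enolisable neopentyl aldehyde without over-oxidation or deformylation.

Step 14
Reactants: 20 aldehyde; 21 (R)-4-benzyl-3-propionyloxazolidin-2-one
Product: 24 (4R)-4-benzyl-3-[(2R,3R)-3-hydroxy-2-methyl-3-(cage-6β-yl)propanoyl]oxazolidin-2-one, via boron enolate 22 (not isolated), via boron aldolate 23 (not isolated)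
Conditions: 21, n-Bu2BOTf, Et3N, CH2Cl2, −78 → 0 °C; 20, −78 → 0 °C; H2O2, MeOH, pH 7 buffer
Reagents that add atoms: none
Why: In the intermolecular Evans syn aldol the (Z)-boron enolate reacts through a closed chair transition state under auxiliary control, forms C1'–C2' and sets the temporary C1' carbinol as R, and the aldehyde is equatorial on the cage, activated by the α-acyl group and has little facial bias of its own.

Step 15
Reactants: 24 aldol adduct
Product: 25 methyl (2R,3R)-3-hydroxy-2-methyl-3-(cage-6β-yl)propanoate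
Conditions: Sm(OTf)3 (10 mol%), MeOH, rt
Reagents that add atoms: methanol CO
Why: Lewis-acid-catalysed methanolysis works because chelation of the imide dicarbonyl activates only the exocyclic acyl group, so the auxiliary leaves under neutral conditions without retro-aldol or lactone opening.

Step 16
Reactants: 25 β-hydroxy ester; 26 prenyl bromide
Product: 28 methyl (2S,3R)-3-hydroxy-2-methyl-2-(3-methylbut-2-en-1-yl)-3-(cage-6β-yl)propanoate, via dilithio dianion 27 (not isolated)
Conditions: LDA (2.5 equiv), THF, −78 → −30 °C; 26, DMPU, −78 → −30 °C; cold aq quench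
Reagents that add atoms: none
Why: In the Fráter–Seebach alkylation the lithium-chelated alkoxide/enolate dianion is attacked on the face away from the very bulky C6 residue, so prenyl enters anti to the hydroxyl group and quaternary C2' gets the target configuration.

Step 17
Reactants: 28 hindered carbinol
Product: 29 methyl (S)-2-methyl-2-(3-methylbut-2-en-1-yl)-3-oxo-3-(cage-6β-yl)propanoate
Conditions: Dess–Martin periodinane, pyridine, CH2Cl2, rt
Reagents that add atoms: none
Why: Dess–Martin oxidation, helped by relief of strain at the doubly neopentyl carbinol, erases the temporary C1' stereocentre, while C2' and C6 are quaternary and cannot epimerise.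

Step 18
Reactants: 29 keto lactone ester
Product: 30 6α-acetyl-1α-hydroxy compound (opened cage, 4α-OTES, 6β-C(=O)–C2'(Me)(prenyl)–CO2Me)
Conditions: MeLi (1.1 equiv), Et2O/THF, −78 °C; aq NH4Cl at −78 °C
Reagents that add atoms: methyllithium [Li]C
Why: A single organolithium addition hits the strained, ketone-activated lactone ahead of the acyclic α-quaternary methyl ester and the doubly neopentyl ketone, the tetrahedral lithium adduct survives at −78 °C so no second addition occurs, and the substrate has no acidic proton.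

Step 19
Reactants: 30 hydroxy ketone
Product: 31 1α,4α-bis(triethylsilyloxy) acetyl keto ester
Conditions: Et3SiOTf, 2,6-lutidine, CH2Cl2, −78 → 0 °C
Reagents that add atoms: triethylsilyl trifluoromethanesulfonate CC[Si](CC)(CC)OS(=O)(=O)C(F)(F)F
Why: Silylation of the liberated tertiary alcohol removes the alkoxide that could otherwise add to the acetyl group and trigger a retro-Claisen cleavage in the next step.

Step 20
Reactants: 31 acetyl keto ester
Product: 32 spiro-trione (enol form, C4'–H; 1α,4α-bis-OTES)
Conditions: KHMDS (2.5 equiv), THF, −78 °C → rt; 1 M HCl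
Reagents that add atoms: none
Why: In the Dieckmann condensation the acetyl CH3 is the only enolisable position, its enolate attacks the C3' ester in a six-membered closure, and formation of the acidic 1,3-dione anion drives the reaction and corrects any O-acylation.

Step 21
Reactants: 32 spiro-trione; 33 (S)-2-methylbutanoic acid
Product: 35 bis-TES ether of the target, via enol ester 34 (not isolated)
Conditions: 33, DCC, DMAP, CH2Cl2, rt
Reagents that add atoms: none
Why: Steglich O-acylation of the 1,3-dione is followed by DMAP-mediated O→C acyl migration to the stabilised β-triketone, the silyl ethers are inert, and the α-alkyl stereocentre of the chiral-pool acid is carried over without strong base.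

Step 22
Reactants: 35 bis-silyl ether
Product: 36 target
Conditions: HF·pyridine, pyridine, THF, 0 °C → rt
Reagents that add atoms: none
Why: Buffered fluoride desilylation frees both tertiary alcohols without ionising them or touching the prenyl group and the enolised triketone.

**Compound list**
1 | cyclopent-2-en-1-one | O=C1C=CCC1 | starting material
2 | isopropenylmagnesium bromide | CC(=C)[Mg]Br | starting material
3 | isopropenylzinc chloride | CC(=C)[Zn]Cl | intermediate
4 | (S)-trimethyl{[3-(prop-1-en-2-yl)cyclopent-1-en-1-yl]oxy}silane | C[Si](C)(C)OC1=C[C@H](CC1)C(C)=C | intermediate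
5 | (2S,3S)-2-[(dimethylamino)methyl]-3-(prop-1-en-2-yl)cyclopentan-1-one | CN(C)C[C@@H]1[C@H](CCC1=O)C(C)=C | intermediate
6 | dibenzyl malonate | O=C(CC(=O)OCc1ccccc1)OCc1ccccc1 | starting material
7 | methiodide of 5 | C[N+](C)(C)C[C@@H]1[C@H](CCC1=O)C(C)=C.[I-] | intermediate
8 | (R)-2-methylidene-3-(prop-1-en-2-yl)cyclopentan-1-one | C=C1[C@H](CCC1=O)C(C)=C | intermediate
9 | dibenzyl 2-{[(1R,5S)-2-oxo-5-(prop-1-en-2-yl)cyclopentyl]methyl}malonate | O=C(OCc1ccccc1)C(C[C@@H]1[C@H](CCC1=O)C(C)=C)C(=O)OCc1ccccc1 | intermediate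
10 | dibenzyl 2-{[(1R,2S)-2-(3-chloroprop-1-en-2-yl)-5-oxocyclopentyl]methyl}malonate | O=C(OCc1ccccc1)C(C[C@@H]1[C@H](CCC1=O)C(=C)CCl)C(=O)OCc1ccccc1 | intermediate
11 | dibenzyl (3aS,7aR)-4-methylidene-1-oxooctahydro-6H-indene-6,6-dicarboxylate (trans) | O=C(OCc1ccccc1)C1(C[C@@H]2[C@H](CCC2=O)C(=C)C1)C(=O)OCc1ccccc1 | intermediate
12 | dibenzyl (3aS,7aS)-4-methylidene-1-oxooctahydro-6H-indene-6,6-dicarboxylate (cis) | O=C(OCc1ccccc1)C1(C[C@H]2[C@H](CCC2=O)C(=C)C1)C(=O)OCc1ccccc1 | intermediate
13 | dibenzyl (1R,3aS,7aS)-1-hydroxy-1-methyl-4-methylideneoctahydro-6H-indene-6,6-dicarboxylate | O=C(OCc1ccccc1)C1(C[C@H]2[C@H](CC[C@@]2(C)O)C(=C)C1)C(=O)OCc1ccccc1 | intermediate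
14 | cage lactone, 6β-CO2Bn, 4-methylidene | O=C(OCc1ccccc1)[C@]1(C[C@H]2[C@H](CC[C@@]2(C)O3)C(=C)C1)C3=O | intermediate
15 | cage lactone, 6β-CO2Bn, 4-oxo | O=C(OCc1ccccc1)[C@]1(C[C@H]2[C@H](CC[C@@]2(C)O3)C(=O)C1)C3=O | intermediate
16 | cage lactone, 6β-CO2Bn, 4α-OH, 4β-Me | O=C(OCc1ccccc1)[C@]1(C[C@H]2[C@H](CC[C@@]2(C)O3)[C@](C)(O)C1)C3=O | intermediate
17 | cage lactone, 6β-CO2Bn, 4α-OTES, 4β-Me | O=C(OCc1ccccc1)[C@]1(C[C@H]2[C@H](CC[C@@]2(C)O3)[C@](C)(O[Si](CC)(CC)CC)C1)C3=O | intermediate
18 | cage lactone 6β-carboxylic acid | OC(=O)[C@]1(C[C@H]2[C@H](CC[C@@]2(C)O3)[C@](C)(O[Si](CC)(CC)CC)C1)C3=O | intermediate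
19 | cage lactone, 6β-CH2OH | OC[C@]1(C[C@H]2[C@H](CC[C@@]2(C)O3)[C@](C)(O[Si](CC)(CC)CC)C1)C3=O | intermediate
20 | cage lactone 6β-carbaldehyde | O=C[C@]1(C[C@H]2[C@H](CC[C@@]2(C)O3)[C@](C)(O[Si](CC)(CC)CC)C1)C3=O | intermediate
21 | (R)-4-benzyl-3-propionyloxazolidin-2-one | CCC(=O)N1[C@H](Cc2ccccc2)COC1=O | starting material
22 | (Z)-dibutylboron enolate of 21 | C/C=C(\OB(CCCC)CCCC)N1[C@H](Cc2ccccc2)COC1=O | intermediate
23 | dibutylboron aldolate of 24 | C[C@@H](C(=O)N1[C@H](Cc2ccccc2)COC1=O)[C@@H](OB(CCCC)CCCC)[C@]3(C[C@H]4[C@H](CC[C@@]4(C)O5)[C@](C)(O[Si](CC)(CC)CC)C3)C5=O | intermediate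
24 | Evans syn aldol adduct (2R,3R) | C[C@@H](C(=O)N1[C@H](Cc2ccccc2)COC1=O)[C@@H](O)[C@]3(C[C@H]4[C@H](CC[C@@]4(C)O5)[C@](C)(O[Si](CC)(CC)CC)C3)C5=O | intermediate
25 | methyl (2R,3R)-3-hydroxy-2-methyl-3-(cage-6β-yl)propanoate | C[C@@H](C(=O)OC)[C@@H](O)[C@]1(C[C@H]2[C@H](CC[C@@]2(C)O3)[C@](C)(O[Si](CC)(CC)CC)C1)C3=O | intermediate
26 | prenyl bromide (1-bromo-3-methylbut-2-ene) | CC(C)=CCBr | starting material
27 | dilithio alkoxide/enolate of 25 | [Li]O/C(OC)=C(/C)[C@@H](O[Li])[C@]1(C[C@H]2[C@H](CC[C@@]2(C)O3)[C@](C)(O[Si](CC)(CC)CC)C1)C3=O | intermediate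
28 | methyl (2S,3R)-3-hydroxy-2-methyl-2-prenyl-3-(cage-6β-yl)propanoate | COC(=O)[C@@](C)(CC=C(C)C)[C@@H](O)[C@]1(C[C@H]2[C@H](CC[C@@]2(C)O3)[C@](C)(O[Si](CC)(CC)CC)C1)C3=O | intermediate
29 | methyl (S)-2-methyl-2-prenyl-3-oxo-3-(cage-6β-yl)propanoate | COC(=O)[C@@](C)(CC=C(C)C)C(=O)[C@]1(C[C@H]2[C@H](CC[C@@]2(C)O3)[C@](C)(O[Si](CC)(CC)CC)C1)C3=O | intermediate
30 | 6α-acetyl-1α-hydroxy keto ester (4α-OTES) | COC(=O)[C@@](C)(CC=C(C)C)C(=O)[C@]1(C[C@H]2[C@H](CC[C@@]2(C)O)[C@](C)(O[Si](CC)(CC)CC)C1)C(C)=O | intermediate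
31 | 6α-acetyl keto ester, 1α,4α-bis-OTES | COC(=O)[C@@](C)(CC=C(C)C)C(=O)[C@]1(C[C@H]2[C@H](CC[C@@]2(C)O[Si](CC)(CC)CC)[C@](C)(O[Si](CC)(CC)CC)C1)C(C)=O | intermediate
32 | spiro-trione (enol), 1α,4α-bis-OTES | C1=C(O)[C@@](C)(CC=C(C)C)C(=O)[C@]2(C[C@H]3[C@H](CC[C@@]3(C)O[Si](CC)(CC)CC)[C@](C)(O[Si](CC)(CC)CC)C2)C1=O | intermediate
33 | (S)-2-methylbutanoic acid | CC[C@H](C)C(=O)O | starting material
34 | enol (S)-2-methylbutanoate of 32 | C1=C(OC(=O)[C@@H](C)CC)[C@@](C)(CC=C(C)C)C(=O)[C@]2(C[C@H]3[C@H](CC[C@@]3(C)O[Si](CC)(CC)CC)[C@](C)(O[Si](CC)(CC)CC)C2)C1=O | intermediate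
35 | bis-TES ether of the target | CC[C@H](C)C(=O)C1=C(O)[C@@](C)(CC=C(C)C)C(=O)[C@]2(C[C@H]3[C@H](CC[C@@]3(C)O[Si](CC)(CC)CC)[C@](C)(O[Si](CC)(CC)CC)C2)C1=O | intermediate
36 | target | CC[C@H](C)C(=O)C1=C(O)[C@@](C)(CC=C(C)C)C(=O)[C@]2(C[C@H]3[C@H](CC[C@@]3(C)O)[C@](C)(O)C2)C1=O | target

**Total step count:** 22. **Longest linear sequence:** 22 (1 → 36). All other fragments are bought.

**Three steps most likely to fail**

Step 1. Alkenylzinc transfer to rhodium with silyl trapping is the least precedented step, so conversion or ee may be poor. The fallback gives up enolate trapping and lets a tether decide the regiochemistry. It sets out from 1.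
- Aqueous Hayashi–Miyaura addition of potassium isopropenyltrifluoroborate ([Rh(cod)2]BF4, (S)-BINAP, toluene/H2O) gives (S)-3-(prop-1-en-2-yl)cyclopentan-1-one F1.
- NCS/PhSeCl gives (S)-3-(3-chloroprop-1-en-2-yl)cyclopentan-1-one F2.
- Alkylation of 6 (NaH) gives dibenzyl 2-{2-[(S)-3-oxocyclopentyl]prop-2-en-1-yl}malonate F3.
- C7 is then brought in on the malonate side: aqueous formaldehyde/KHCO3 gives the hydroxymethyl malonate F4, and Dess–Martin oxidation gives the formyl malonate F5.
- An intramolecular aldol condensation (pyrrolidinium acetate) can reach only C7a and gives the bicyclic enone F6.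
- Conjugate reduction with [(Ph3P)CuH]6 and DBU equilibration come back to the route at 12.

Step 16. The dianion is very crowded, and the lithium aldolate of 28 can undergo retro-aldol cleavage. The fallback replaces substrate control by catalyst control on a soft enolate. It sets out from 25.
- Dess–Martin oxidation gives the α-methyl β-keto ester F7 as a C2' epimer mixture.
- F7 is C-prenylated with 26 under solid–liquid phase-transfer conditions (K2CO3, toluene, a chiral binaphthyl-derived N-spiro quaternary ammonium bromide, 0 °C).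
- This comes back to the route at 29. No alkoxide is ever present, so retro-aldol is excluded.

Step 18. MeLi must distinguish the lactone from the methyl ester, and the tetrahedral adduct could fragment by retro-Claisen cleavage. The fallback separates ring opening from C–C bond formation. It sets out from 29.
- MeNH(OMe)·HCl/i-PrMgCl (THF, −20 °C) opens only the strained lactone to the 6α-Weinreb amide F8.
- The chelated adduct of F8 with MeMgBr (0 °C) cannot over-add, and at this temperature the Grignard reagent does not touch the α-quaternary ester.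
- Work-up comes back to the route at 30.

**Further compounds**
F1 | step 1 | (S)-3-(prop-1-en-2-yl)cyclopentan-1-one | C1[C@H](CCC1=O)C(C)=C
F2 | step 1 | (S)-3-(3-chloroprop-1-en-2-yl)cyclopentan-1-one | C1[C@H](CCC1=O)C(=C)CCl
F3 | step 1 | dibenzyl 2-{2-[(S)-3-oxocyclopentyl]prop-2-en-1-yl}malonate | C1[C@H](CCC1=O)C(=C)CC(C(=O)OCc2ccccc2)C(=O)OCc2ccccc2
F4 | step 1 | dibenzyl 2-(hydroxymethyl)-2-{2-[(S)-3-oxocyclopentyl]prop-2-en-1-yl}malonate | C1[C@H](CCC1=O)C(=C)CC(CO)(C(=O)OCc2ccccc2)C(=O)OCc2ccccc2
F5 | step 1 | dibenzyl 2-formyl-2-{2-[(S)-3-oxocyclopentyl]prop-2-en-1-yl}malonate | C1[C@H](CCC1=O)C(=C)CC(C=O)(C(=O)OCc2ccccc2)C(=O)OCc2ccccc2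
F6 | step 1 | dibenzyl (3aR)-4-methylidene-1-oxo-1,2,3,3a,4,5-hexahydro-6H-indene-6,6-dicarboxylate | O=C(OCc1ccccc1)C1(C=C2[C@H](CCC2=O)C(=C)C1)C(=O)OCc1ccccc1
F7 | step 16 | methyl 2-methyl-3-oxo-3-(cage-6β-yl)propanoate (C2' epimers) | COC(=O)C(C)C(=O)[C@]1(C[C@H]2[C@H](CC[C@@]2(C)O3)[C@](C)(O[Si](CC)(CC)CC)C1)C3=O
F8 | step 18 | 6α-(N-methoxy-N-methylcarbamoyl)-1α-hydroxy keto ester (4α-OTES) | COC(=O)[C@@](C)(CC=C(C)C)C(=O)[C@]1(C[C@H]2[C@H](CC[C@@]2(C)O)[C@](C)(O[Si](CC)(CC)CC)C1)C(=O)N(C)OC
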